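## Retrosynthetic overview

1. The strategy rests on the all-carbon spiro centre C4'. It is shared by ring D (C7–C8–C14–C4'–C10') and the thujane cyclopentane ring E (C4'–C3'–C2'–C1'–C5', fused to cyclopropane ring F C1'–C5'–C6'). C4' carries C14, C10', C3' and C5', with C14 on the C6' face. This is the pattern left when a 2-aryl-norcar-2-ene oxide contracts and expels C10' as a formyl carbon.
2. The target comes from a catechol by oxidation and a C7-H shift that forms the C7=C8 quinone methide. The catechol comes from a keto aldehyde in which a C7–C10' aldol closes ring D.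
3. The keto aldehyde comes from a C4'–C10' epoxide in a six-membered ring. A shift of C3' from C10' to C4' makes ring E. The epoxide follows from a C14–C4' Negishi coupling of a 14-bromo C6-ketal abietane with a norcarenyl triflate.
4. Abietane half: ring C is bought, rings A and B come from an enantioselective polyene cyclisation, C6=O comes by way of the Δ6 alkene, and C5 is then epimerised to the A/B-cis fusion that the target has. Norcarane half: CBS reduction followed by hydroxyl-directed cyclopropanation.
5. Ring order: C, then A and B. Separately, F on a six-membered carrier ring, then E by contraction, then D.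

Key step: step 20

## Remarks on the chemistry

- **Numbering.** The abietane carbons are C1–C20 and the monoterpene carbons are C1'–C10'. C4' is the spiro carbon, C10' the carbinol carbon and C6' the cyclopropane CH2. The terms α and β refer to the abietane faces, with C20 β.
- **Reading of the target.** The configuration is 5R,10S,4'S,10'R,1'R,5'S.
  - H-5 is β, cis to C20, so the A/B fusion is cis.
  - The 10'-OH is β and cis to C3' on ring D.
  - C14 is syn to C6' on ring E.
- **Assumption.** The (R)-binaphthol tin acid of step 11 and the (S)-oxazaborolidine of step 2 are taken to act in their usual sense. If not, the mirror-image ligand is used.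
- **Stereochemical purity.** Any A/B-cis isomer formed in step 11 is (5S,10R). It must be removed by chromatography before step 15, because it belongs to the mirror-image series of 22.
- **Protecting groups.** The phenols are carried as benzyl ethers. The final deprotection is then neutral and does not expose the β-hydroxy ketone 33 to a boron halide.

## Route

Step 1
Reactants: 1 3-ethoxycyclohex-2-en-1-one
Product: 3 3-isopropylcyclohex-2-en-1-one, via tertiary magnesium alkoxide 2 (not isolated)
Conditions: i-PrMgCl, THF, 0 °C; then 1 M HCl, 23 °C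
Reagents that add atoms: isopropylmagnesium chloride, CC(C)[Mg]Cl; water, O
Why: Stork–Danheiser transposition, in which 1,2-addition to the vinylogous ester, acid hydrolysis of the enol ether and loss of the tertiary hydroxyl give the 3-alkyl enone; no stereocentre is formed.

Step 2
Reactants: 3 3-isopropylcyclohex-2-en-1-one
Product: 4 (R)-3-isopropylcyclohex-2-en-1-ol
Conditions: (S)-2-methyl-CBS-oxazaborolidine (10 mol %), BH3·SMe2, THF, −30 °C; MeOH
Reagents that add atoms: none
Why: Corey–Bakshi–Shibata reduction, in which the alkene arm acts as the large substituent so that the (S)-catalyst should give the R carbinol (future C4'), a relay centre for C1' and C5'.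

Step 3
Reactants: 4 (R)-3-isopropylcyclohex-2-en-1-ol
Product: 5 (1S,2R,6R)-6-isopropylbicyclo[4.1.0]heptan-2-ol
Conditions: Et2Zn, CH2I2, CH2Cl2, −10 → 23 °C
Reagents that add atoms: diiodomethane, ICI
Why: Hydroxyl-directed Simmons–Smith cyclopropanation (Furukawa variant), in which the zinc-bound oxygen delivers C6' to the alkene face syn to it and so fixes C1' (R) and C5' (S) and closes ring F.

Step 4
Reactants: 5 (1S,2R,6R)-6-isopropylbicyclo[4.1.0]heptan-2-ol
Product: 6 (1S,6R)-6-isopropylbicyclo[4.1.0]heptan-2-one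
Conditions: Dess–Martin periodinane, CH2Cl2, 23 °C
Reagents that add atoms: none
Why: Dess–Martin oxidation of the cyclopropyl carbinol under neutral conditions removes the relay centre and leaves the cyclopropane, C1' and C5' untouched.

Step 5
Reactants: 6 (1S,6R)-6-isopropylbicyclo[4.1.0]heptan-2-one
Product: 8 (1S,6R)-6-isopropylbicyclo[4.1.0]hept-2-en-2-yl trifluoromethanesulfonate, via lithium enolate 7 (not isolated)
Conditions: LiHMDS, THF, −78 °C; PhNTf2, −78 → 0 °C
Reagents that add atoms: N-phenylbis(trifluoromethanesulfonimide), O=S(=O)(N(c1ccccc1)S(=O)(=O)C(F)(F)F)C(F)(F)F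
Why: Enolate O-sulfonylation (enol triflate synthesis), which is regioselective because only C10'-H can be removed, an enolate towards bridgehead C5' being a strained alkylidene-cyclopropane.

Step 6
Reactants: 9 3-bromo-4,5-dihydroxybenzaldehyde
Product: 10 3,4-bis(benzyloxy)-5-bromobenzaldehyde
Conditions: BnBr, K2CO3, DMF, 60 °C
Reagents that add atoms: benzyl bromide, BrCc1ccccc1
Why: Williamson ether synthesis on both phenols (future O11 and O12), with the substitution pattern of ring C fixed by the purchased arene.

Step 7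
Reactants: 10 3,4-bis(benzyloxy)-5-bromobenzaldehyde
Product: 11 3,4-bis(benzyloxy)-5-isopropylbenzaldehyde
Conditions: i-PrZnBr, Pd(OAc)2 (1 mol %), CPhos (2 mol %), THF–toluene, 23 °C
Reagents that add atoms: isopropylzinc bromide, CC(C)[Zn]Br
Why: Negishi coupling of a secondary alkylzinc halide, in which the biaryl phosphine favours reductive elimination over β-hydride elimination, so the branched group on C13 is kept and the aldehyde is tolerated.

Step 8
Reactants: 11 3,4-bis(benzyloxy)-5-isopropylbenzaldehyde
Product: 12 [3,4-bis(benzyloxy)-5-isopropylphenyl]methanol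
Conditions: NaBH4, MeOH, 0 °C
Reagents that add atoms: none
Why: Borohydride reduction of the aldehyde carbon (future C7).

Step 9
Reactants: 12 [3,4-bis(benzyloxy)-5-isopropylphenyl]methanol
Product: 13 1,2-bis(benzyloxy)-5-(chloromethyl)-3-isopropylbenzene
Conditions: SOCl2, CH2Cl2, 0 °C
Reagents that add atoms: thionyl chloride, O=S(Cl)Cl
Why: Chlorodehydroxylation of an electron-rich benzylic alcohol through its chlorosulfite, with the chloride used without storage.

Step 10
Reactants: 13 1,2-bis(benzyloxy)-5-(chloromethyl)-3-isopropylbenzene; 14 geranyl bromide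
Product: 16 (E)-1,2-bis(benzyloxy)-5-(4,8-dimethylnona-3,7-dien-1-yl)-3-isopropylbenzene, via benzylic Grignard reagent 15 (not isolated)
Conditions: Mg, THF, 0 °C; then 14, Li2CuCl4 (3 mol %), THF, −10 → 23 °C
Reagents that add atoms: none
Why: Copper-catalysed coupling of a benzylic Grignard reagent with an allylic bromide at its primary terminus (SN2 mode) forms C6–C7 and keeps the E geometry of C5=C10, on which the ring-fusion stereochemistry depends.

Step 11
Reactants: 16 (E)-1,2-bis(benzyloxy)-5-(4,8-dimethylnona-3,7-dien-1-yl)-3-isopropylbenzene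
Product: 18 (5S,10S)-11,12-bis(benzyloxy)abieta-8,11,13-triene, via monocyclic cyclohexene 17 (not isolated)
Conditions: SnCl4·(R)-2-(2-fluorobenzyloxy)-2'-hydroxy-1,1'-binaphthyl (1.1 equiv), toluene, −78 °C; then CF3CO2H, SnCl4, CH2Cl2, −78 °C
Reagents that add atoms: none
Why: Enantioselective proton-initiated polyene cyclisation with a Lewis-acid-assisted chiral Brønsted acid, in which face-selective protonation at C3 and chair–chair folding of the E alkene give anti addition (H-5 α, C20 β), the arene closes at C9 next to O11 and not at the position beside the isopropyl group, and the achiral acid closes ring B in material that stopped at 17.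

Step 12
Reactants: 18 (5S,10S)-11,12-bis(benzyloxy)abieta-8,11,13-triene
Product: 19 (5S,10S)-11,12-bis(benzyloxy)abieta-6,8,11,13-tetraene
Conditions: DDQ (1.1 equiv), 1,4-dioxane, 80 °C
Reagents that add atoms: none
Why: Quinone dehydrogenation, in which hydride abstraction at C7 (cation stabilised by the para O12) and loss of H-6 give the styrene, quaternary C4 and C10 block aromatisation, and aryl benzyl ethers are poor hydride donors.

Step 13
Reactants: 19 (5S,10S)-11,12-bis(benzyloxy)abieta-6,8,11,13-tetraene
Product: 20 (5S,10S)-11,12-bis(benzyloxy)-6α,7α-epoxyabieta-8,11,13-triene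
Conditions: DMDO, acetone–CH2Cl2, 0 °C
Reagents that add atoms: dimethyldioxirane, CC1(C)OO1
Why: Dioxirane epoxidation of the styrene-type alkene from the α face, opposite the axial C19 and C20 methyl groups; the centres at C6 and C7 are lost again in step 14.

Step 14
Reactants: 20 (5S,10S)-11,12-bis(benzyloxy)-6α,7α-epoxyabieta-8,11,13-triene
Product: 21 (5S,10S)-11,12-bis(benzyloxy)abieta-8,11,13-trien-6-one
Conditions: BF3·OEt2 (20 mol %), CH2Cl2, −40 °C
Reagents that add atoms: none
Why: Meinwald rearrangement with 1,2-hydride shift, in which benzylic C7–O ionisation and migration of H-6 to C7 put the carbonyl at C6, the usual course for 6,7-epoxides of abietatrienes; C5 stays S.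

Step 15
Reactants: 21 (5S,10S)-11,12-bis(benzyloxy)abieta-8,11,13-trien-6-one
Product: 22 (5R,10S)-11,12-bis(benzyloxy)abieta-8,11,13-trien-6-one
Conditions: NaOMe, MeOH–THF, 65 °C, argon
Reagents that add atoms: none
Why: Thermodynamic epimerisation α to a ketone, in which the trans ketone suffers the syn-axial C19/C20 contact and near-eclipsing of C6=O with the equatorial C4 methyl, strain that the A/B-cis form relieves (the same bias makes 5β-H the stable form of 6,7-dioxoabietatrienes), so C5 should settle as R while quaternary C10 is untouched.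

Step 16
Reactants: 22 (5R,10S)-11,12-bis(benzyloxy)abieta-8,11,13-trien-6-one
Product: 23 (5R,10S)-11,12-bis(benzyloxy)-6,6-(ethylenedioxy)abieta-8,11,13-triene
Conditions: HOCH2CH2OH, p-TsOH (5 mol %), benzene, reflux, Dean–Stark
Reagents that add atoms: ethylene glycol, OCCO
Why: Acid-catalysed ketalisation with azeotropic water removal, in which the cis ketone lacks the methyl pair that would stand syn-axial to a 6β oxygen in the trans series, and acid enolisation cannot erode a centre already at equilibrium.

Step 17
Reactants: 23 (5R,10S)-11,12-bis(benzyloxy)-6,6-(ethylenedioxy)abieta-8,11,13-triene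
Product: 24 (5R,10S)-11,12-bis(benzyloxy)-14-bromo-6,6-(ethylenedioxy)abieta-8,11,13-triene
Conditions: NBS, MeCN, 0 → 23 °C, dark
Reagents that add atoms: N-bromosuccinimide, O=C1CCC(=O)N1Br
Why: Electrophilic aromatic bromination at C14, the only free position of ring C and para to O11, with polar solvent and darkness suppressing radical attack at C7 and at the benzyl CH2 groups.

Step 18
Reactants: 24 (5R,10S)-11,12-bis(benzyloxy)-14-bromo-6,6-(ethylenedioxy)abieta-8,11,13-triene; 8 (1S,6R)-6-isopropylbicyclo[4.1.0]hept-2-en-2-yl trifluoromethanesulfonate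
Product: 27 (5R,10S)-11,12-bis(benzyloxy)-6,6-(ethylenedioxy)-14-[(1S,6R)-6-isopropylbicyclo[4.1.0]hept-2-en-2-yl]abieta-8,11,13-triene, via aryllithium 25 (not isolated), via arylzinc chloride 26 (not isolated)
Conditions: n-BuLi, THF, −78 °C; ZnCl2, −78 → 23 °C; then 8, Pd2(dba)3 (2.5 mol %), SPhos (10 mol %), THF, 60 °C
Reagents that add atoms: none
Why: Negishi coupling, in which bromine–lithium exchange, transmetalation to zinc and coupling on zerovalent palladium form C14–C4', arylzinc reagents transmetalating well at di-ortho-substituted centres where an electron-rich boronate would protodeboronate; no stereocentre is touched.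

Step 19
Reactants: 27 (5R,10S)-11,12-bis(benzyloxy)-6,6-(ethylenedioxy)-14-[(1S,6R)-6-isopropylbicyclo[4.1.0]hept-2-en-2-yl]abieta-8,11,13-triene
Product: 28 C4'–C10' epoxide of 27 with oxygen anti to C6' (4'S,10'S,1'R,5'S)
Conditions: DMDO, acetone–CH2Cl2, −20 °C
Reagents that add atoms: dimethyldioxirane, CC1(C)OO1
Why: Neutral dioxirane epoxidation (no acid, so the labile tertiary cyclopropylcarbinyl epoxide survives), in which C6' screens one face of the norcarene as in 2-carene, so oxygen arrives anti to C6' and sets C4' and C10', while ring C stands perpendicular to the alkene and hinders both faces alike.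

Step 20
Reactants: 28 C4'–C10' epoxide of 27 with oxygen anti to C6' (4'S,10'S,1'R,5'S)
Product: 29 (5R,10S)-11,12-bis(benzyloxy)-6,6-(ethylenedioxy)-14-[(1S,2S,5R)-2-formyl-5-isopropylbicyclo[3.1.0]hexan-2-yl]abieta-8,11,13-triene
Conditions: MeAl(OC6H2-2,6-t-Bu2-4-Br)2 (2 equiv, from AlMe3 and 4-bromo-2,6-di-tert-butylphenol), CH2Cl2, −78 °C
Reagents that add atoms: none
Why: Proposed new method: the bulky aluminium Lewis acid binds the epoxide oxygen on the open face anti to C6', the C4'–O bond stretches (C4' is tertiary and cyclopropylcarbinyl but only weakly benzylic, because the hexasubstituted ring C is held perpendicular), and the C10'–C3' σ bond shifts to the rear lobe of C4' while C10'–O becomes the aldehyde, a Meinwald rearrangement with 1,2-alkyl shift. The closest known reactions are the Lewis-acid contraction of 1-arylcyclohexene oxides to 1-arylcyclopentanecarbaldehydes and the aluminium-phenoxide rearrangement of trisubstituted epoxides to aldehydes; what has not been shown is their course beside a fused cyclopropane. Ring E (C4'–C3'–C2'–C1'–C5') is closed by contraction of the six-membered ring through this shift, with C10' extruded as the formyl carbon, and not by an end-to-end cyclisation. The one new stereocentre, quaternary C4', is fixed by the stereospecific anti course: C3' enters opposite the departing oxygen, so the formyl group stays on the former oxygen face (anti to C6') and C14 ends syn to C6' (4'S), the epoxide face having been set by C6' in step 19. Three selectivities are needed: C3' over H-10' migration, a shift faster than cleavage of the C5'–C1' cyclopropane bond, and activation of the epoxide in preference to the dioxolane. They are addressed by the bulk of the aluminium phenoxide (it disfavours the hydride-shift rotamer and cannot reach the neopentyl-type ketal oxygens), by the near-orthogonality of the in-ring C5'–C1' bond to the developing p orbital at C4', and by a non-nucleophilic medium at −78 °C.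

Step 21
Reactants: 29 (5R,10S)-11,12-bis(benzyloxy)-6,6-(ethylenedioxy)-14-[(1S,2S,5R)-2-formyl-5-isopropylbicyclo[3.1.0]hexan-2-yl]abieta-8,11,13-triene
Product: 30 (5R,10S)-11,12-bis(benzyloxy)-14-[(1S,2S,5R)-2-formyl-5-isopropylbicyclo[3.1.0]hexan-2-yl]abieta-8,11,13-trien-6-one
Conditions: 1 M HCl, THF, 23 °C
Reagents that add atoms: water, O
Why: Acid-catalysed acetal hydrolysis helped by release of strain around C6, in which the formyl group on quaternary C4' cannot enolise, C5 is at its equilibrium configuration, and dilute acid at room temperature should neither open the unactivated cyclopropane nor dehydrate any aldol formed adventitiously.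

Step 22
Reactants: 30 (5R,10S)-11,12-bis(benzyloxy)-14-[(1S,2S,5R)-2-formyl-5-isopropylbicyclo[3.1.0]hexan-2-yl]abieta-8,11,13-trien-6-one
Product: 33 pentacyclic aldol with 7α-H and 10'β-OH (5R,7S,10S,4'S,10'S,1'R,5'S), via lithium enolate 31 (not isolated), via lithium aldolate 32 (not isolated)
Conditions: LiHMDS (1.05 equiv), THF, −78 °C; AcOH, −78 °C
Reagents that add atoms: none
Why: Intramolecular aldol addition (5-enolexo-exo-trig closure of ring D), in which the base removes the benzylic C7-H faster than it adds to the neopentyl aldehyde and leaves C5-H (flanked by two quaternary carbons) alone, a lithium chelate between O6 and O10' places the new oxygen cis to C6 on ring D, C10' should tilt to the β face because the other envelope presses C5'/C6' against the C13 isopropyl group, which together predict 7α-H and 10'β-OH, and the cold acid quench forestalls E1cB loss of water.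

Step 23
Reactants: 33 pentacyclic aldol with 7α-H and 10'β-OH (5R,7S,10S,4'S,10'S,1'R,5'S)
Product: 34 11,12-catechol of 33
Conditions: H2 (1 atm), Pd/C (10 wt %), EtOAc, 23 °C; filtered under argon
Reagents that add atoms: none
Why: Catalytic hydrogenolysis of both aryl benzyl ethers under neutral conditions, which spares the β-hydroxy ketone (C10'–O is not benzylic), the C6 ketone and the alkyl-substituted cyclopropane.

Step 24
Reactants: 34 11,12-catechol of 33
Product: 36 target CNP0178265.1 (5R,10S,4'S,10'R,1'R,5'S), via 11,12-ortho-quinone 35 (not isolated)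
Conditions: Ag2O, Et2O, 23 °C
Reagents that add atoms: none
Why: Catechol oxidation followed by a prototropic shift, in which the ortho-quinone passes its acidic C7-H (α to C6=O and vinylogous to C11=O) to O11 and gives the 11-hydroxy-12-oxo C7=C8 quinone methide as 6-oxo-11,12-catechols of this class do; C7 is erased and all six remaining stereocentres are untouched.

## Compound list

1 | 3-ethoxycyclohex-2-en-1-one | CCOC1=CC(=O)CCC1 | starting material
2 | chloromagnesium 3-ethoxy-1-isopropylcyclohex-2-en-1-olate (racemic) | CCOC1=CC(O[Mg]Cl)(C(C)C)CCC1 | intermediate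
3 | 3-isopropylcyclohex-2-en-1-one | CC(C)C1=CC(=O)CCC1 | intermediate
4 | (R)-3-isopropylcyclohex-2-en-1-ol | O[C@@H]1CCCC(C(C)C)=C1 | intermediate
5 | (1S,2R,6R)-6-isopropylbicyclo[4.1.0]heptan-2-ol | O[C@@H]1CCC[C@]2(C(C)C)C[C@H]12 | intermediate
6 | (1S,6R)-6-isopropylbicyclo[4.1.0]heptan-2-one | O=C1CCC[C@]2(C(C)C)C[C@H]12 | intermediate
7 | lithium enolate of 6 | [Li]OC1=CCC[C@]2(C(C)C)C[C@H]12 | intermediate
8 | (1S,6R)-6-isopropylbicyclo[4.1.0]hept-2-en-2-yl triflate | O=S(=O)(OC1=CCC[C@]2(C(C)C)C[C@H]12)C(F)(F)F | intermediate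
9 | 3-bromo-4,5-dihydroxybenzaldehyde | O=Cc1cc(O)c(O)c(Br)c1 | starting material
10 | 3,4-bis(benzyloxy)-5-bromobenzaldehyde | O=Cc1cc(OCc2ccccc2)c(OCc2ccccc2)c(Br)c1 | intermediate
11 | 3,4-bis(benzyloxy)-5-isopropylbenzaldehyde | O=Cc1cc(OCc2ccccc2)c(OCc2ccccc2)c(C(C)C)c1 | intermediate
12 | [3,4-bis(benzyloxy)-5-isopropylphenyl]methanol | OCc1cc(OCc2ccccc2)c(OCc2ccccc2)c(C(C)C)c1 | intermediate
13 | 1,2-bis(benzyloxy)-5-(chloromethyl)-3-isopropylbenzene | ClCc1cc(OCc2ccccc2)c(OCc2ccccc2)c(C(C)C)c1 | intermediate
14 | geranyl bromide | CC(C)=CCC/C(C)=C/CBr | starting material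
15 | [3,4-bis(benzyloxy)-5-isopropylbenzyl]magnesium chloride | Cl[Mg]Cc1cc(OCc2ccccc2)c(OCc2ccccc2)c(C(C)C)c1 | intermediate
16 | (E)-1,2-bis(benzyloxy)-5-(4,8-dimethylnona-3,7-dien-1-yl)-3-isopropylbenzene | CC(C)=CCC/C(C)=C/CCc1cc(OCc2ccccc2)c(OCc2ccccc2)c(C(C)C)c1 | intermediate
17 | (S)-1,2-bis(benzyloxy)-3-isopropyl-5-[2-(2,6,6-trimethylcyclohex-2-en-1-yl)ethyl]benzene | CC1=CCCC(C)(C)[C@@H]1CCc1cc(OCc2ccccc2)c(OCc2ccccc2)c(C(C)C)c1 | intermediate
18 | (5S,10S)-11,12-bis(benzyloxy)abieta-8,11,13-triene | CC(C)c1cc2CC[C@H]3C(C)(C)CCC[C@]3(C)c2c(OCc2ccccc2)c1OCc1ccccc1 | intermediate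
19 | (5S,10S)-11,12-bis(benzyloxy)abieta-6,8,11,13-tetraene | CC(C)c1cc2C=C[C@H]3C(C)(C)CCC[C@]3(C)c2c(OCc2ccccc2)c1OCc1ccccc1 | intermediate
20 | (5S,10S)-11,12-bis(benzyloxy)-6α,7α-epoxyabieta-8,11,13-triene | CC(C)c1cc2[C@@H]4O[C@@H]4[C@H]3C(C)(C)CCC[C@]3(C)c2c(OCc2ccccc2)c1OCc1ccccc1 | intermediate
21 | (5S,10S)-11,12-bis(benzyloxy)abieta-8,11,13-trien-6-one (A/B trans) | CC(C)c1cc2CC(=O)[C@H]3C(C)(C)CCC[C@]3(C)c2c(OCc2ccccc2)c1OCc1ccccc1 | intermediate
22 | (5R,10S)-11,12-bis(benzyloxy)abieta-8,11,13-trien-6-one (A/B cis) | CC(C)c1cc2CC(=O)[C@@H]3C(C)(C)CCC[C@]3(C)c2c(OCc2ccccc2)c1OCc1ccccc1 | intermediate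
23 | (5R,10S)-11,12-bis(benzyloxy)-6,6-(ethylenedioxy)abieta-8,11,13-triene | CC(C)c1cc2CC4(OCCO4)[C@@H]3C(C)(C)CCC[C@]3(C)c2c(OCc2ccccc2)c1OCc1ccccc1 | intermediate
24 | 14-bromo derivative of 23 | CC(C)c1c(Br)c2CC4(OCCO4)[C@@H]3C(C)(C)CCC[C@]3(C)c2c(OCc2ccccc2)c1OCc1ccccc1 | intermediate
25 | C14 aryllithium from 24 | CC(C)c1c([Li])c2CC4(OCCO4)[C@@H]3C(C)(C)CCC[C@]3(C)c2c(OCc2ccccc2)c1OCc1ccccc1 | intermediate
26 | C14 arylzinc chloride from 25 | CC(C)c1c([Zn]Cl)c2CC4(OCCO4)[C@@H]3C(C)(C)CCC[C@]3(C)c2c(OCc2ccccc2)c1OCc1ccccc1 | intermediate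
27 | C14-(norcar-2-en-2-yl) C6-ketal abietane (5R,10S,1'R,5'S) | CC(C)c1c(C4=CCC[C@]5(C(C)C)C[C@H]45)c2CC6(OCCO6)[C@@H]3C(C)(C)CCC[C@]3(C)c2c(OCc2ccccc2)c1OCc1ccccc1 | intermediate
28 | C4'–C10' epoxide of 27, oxygen anti to C6' (4'S,10'S) | CC(C)c1c([C@]45O[C@H]4CC[C@]6(C(C)C)C[C@H]56)c2CC7(OCCO7)[C@@H]3C(C)(C)CCC[C@]3(C)c2c(OCc2ccccc2)c1OCc1ccccc1 | intermediate (key-step precursor)
29 | C14-aryl thujane C4' carbaldehyde on the C6-ketal abietane (4'S) | CC(C)c1c([C@]4(C=O)CC[C@]5(C(C)C)C[C@H]45)c2CC6(OCCO6)[C@@H]3C(C)(C)CCC[C@]3(C)c2c(OCc2ccccc2)c1OCc1ccccc1 | intermediate (key-step product)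
30 | C6 ketone C4' carbaldehyde | CC(C)c1c([C@]4(C=O)CC[C@]5(C(C)C)C[C@H]45)c2CC(=O)[C@@H]3C(C)(C)CCC[C@]3(C)c2c(OCc2ccccc2)c1OCc1ccccc1 | intermediate
31 | C6=C7 lithium enolate of 30 | CC(C)c1c([C@]4(C=O)CC[C@]5(C(C)C)C[C@H]45)c2C=C(O[Li])[C@@H]3C(C)(C)CCC[C@]3(C)c2c(OCc2ccccc2)c1OCc1ccccc1 | intermediate
32 | lithium aldolate of 33 | CC(C)c1c2c3[C@H](C(=O)[C@@H]4C(C)(C)CCC[C@]4(C)c3c(OCc3ccccc3)c1OCc1ccccc1)[C@H](O[Li])[C@]21CC[C@]2(C(C)C)C[C@@H]21 | intermediate
33 | pentacyclic aldol, 7α-H, 10'β-OH, 11,12-dibenzyl ether | CC(C)c1c2c3[C@H](C(=O)[C@@H]4C(C)(C)CCC[C@]4(C)c3c(OCc3ccccc3)c1OCc1ccccc1)[C@H](O)[C@]21CC[C@]2(C(C)C)C[C@@H]21 | intermediate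
34 | 11,12-catechol of 33 | CC(C)c1c2c3[C@H](C(=O)[C@@H]4C(C)(C)CCC[C@]4(C)c3c(O)c1O)[C@H](O)[C@]21CC[C@]2(C(C)C)C[C@@H]21 | intermediate
35 | 11,12-ortho-quinone | CC(C)C1=C2C=3[C@H](C(=O)[C@@H]4C(C)(C)CCC[C@]4(C)C3C(=O)C1=O)[C@H](O)[C@]21CC[C@]2(C(C)C)C[C@@H]21 | intermediate
36 | CNP0178265.1 | CC(C)C1=C2C3=C(C(=O)[C@@H]4C(C)(C)CCC[C@]4(C)C3=C(O)C1=O)[C@H](O)[C@]21CC[C@]2(C(C)C)C[C@@H]21 | target

## Step count and risks

Total step count: 24. Longest linear sequence: 19 (steps 6–24, from 9).

**Step 20 (bears the label).**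
- Several processes may intervene:
  - migration of H-10' instead of C3';
  - cleavage of the C5'–C1' cyclopropane bond by the electron-deficient C4', with ring enlargement;
  - a long-lived cation that loses the anti stereospecificity;
  - diversion of the Lewis acid to the ketal.
- The fallback uses known reaction types, sets out from 24 and comes back at 29. It moves the aryl group instead of a ring carbon.
- Bromide 24 is lithiated (n-BuLi) and formylated with DMF to give the 14-carbaldehyde F1.
- Commercial (+)-sabinene is ozonised to (1S,5R)-sabina ketone F2. LiHMDS and PhNTf2 convert it into its enol triflate F3.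
- A Nozaki–Hiyama–Kishi coupling (CrCl2, NiCl2 catalyst, DMF) joins F3 to F1 and gives the allylic alcohol F4. Both C10' epimers are usable.
- NBS then triggers a halonium-induced semipinacol rearrangement. The bromonium ion forms anti to C6', and ring C migrates from C10' to C4' on the opposite face. This gives the 3'-bromo aldehyde F5 with the 4'R centre.
- Bu3SnH/AIBN at high stannane concentration removes the bromine and gives 29.

**Step 15.**
- The equilibrium at C5 may be incomplete or may lie on the trans side. The C7 enolate may also be autoxidised.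

**Step 22.**
- Facial selectivity at the aldehyde may be poor, the aldol may revert, or water may be lost by an E1cB process to give the conjugated indene-type enone.
- The fallback sets out from 30 and comes back at 33. It replaces the metal enolate by a Lewis-acid aldol.
- TBSOTf/Et3N at −78 °C gives the C6 silyl enol ether F6.
- BF3·OEt2 at −78 °C then closes ring D in an intramolecular Mukaiyama aldol reaction.
- This reaction passes through an open transition state. It is non-basic, and its sense at C10' complements that of the chelated lithium aldol.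

## Further compounds

F1 | step 20 | 14-carbaldehyde of 23 | CC(C)c1c(C=O)c2CC4(OCCO4)[C@@H]3C(C)(C)CCC[C@]3(C)c2c(OCc2ccccc2)c1OCc1ccccc1
F2 | step 20 | (1S,5R)-5-isopropylbicyclo[3.1.0]hexan-2-one (sabina ketone) | O=C1CC[C@]2(C(C)C)C[C@H]12
F3 | step 20 | (1S,5R)-5-isopropylbicyclo[3.1.0]hex-2-en-2-yl triflate | O=S(=O)(OC1=CC[C@]2(C(C)C)C[C@H]12)C(F)(F)F
F4 | step 20 | C14-aryl (thuj-3-en-4-yl) carbinol, C10' epimers | CC(C)c1c(C(O)C4=CC[C@]5(C(C)C)C[C@H]45)c2CC6(OCCO6)[C@@H]3C(C)(C)CCC[C@]3(C)c2c(OCc2ccccc2)c1OCc1ccccc1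
F5 | step 20 | 3'-bromo derivative of 29, bromine cis to the formyl group | CC(C)c1c([C@]4(C=O)[C@@H](Br)C[C@]5(C(C)C)C[C@H]45)c2CC6(OCCO6)[C@@H]3C(C)(C)CCC[C@]3(C)c2c(OCc2ccccc2)c1OCc1ccccc1
F6 | step 22 | C6 tert-butyldimethylsilyl enol ether of 30 | CC(C)c1c([C@]4(C=O)CC[C@]5(C(C)C)C[C@H]45)c2C=C(O[Si](C)(C)C(C)(C)C)[C@@H]3C(C)(C)CCC[C@]3(C)c2c(OCc2ccccc2)c1OCc1ccccc1
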